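**Retrosynthetic overview**
1. Target ⇐ C4 acetylation and C8 desilylation of a hydroxy enoate ⇐ Pd-catalysed methoxycarbonylation of a C5 alkenylstannane ⇐ hydroxyl-directed trans-hydrostannation of a ten-membered cycloalkynol (fixes the ring-trans C5=C6 geometry).
2. Ten-membered ring (formed last): C4–C5 bond by a chromium-catalysed, ligand-controlled iodoalkyne–aldehyde ring closure (new step; sets C4).
3. Seco precursor ⇐ C9–C10 bond by Hosomi–Sakurai union of fragment A (cyclohexenylmethylsilane) and fragment B (lactone aldehyde); sets C9, C10 and the 11(20)-methylidene.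
4. Fragment A (cyclohexane ring, formed first): asymmetric Diels–Alder of methacrolein and 1-acetoxybutadiene (C1, C14), asymmetric vinylation (C2), allylic oxidation, enol triflate and Negishi coupling to the allylsilane.
5. Fragment B (γ-lactone ring, made in parallel): Sonogashira enyne, Sharpless epoxidation, Ti-mediated opening by acrylic acid (C7), copper hydride reductive aldol lactonisation (C8, C17).

Assumption and convention: (E)-3-iodoprop-2-en-1-ol and (E)-buta-1,3-dien-1-yl acetate are taken as commercial; late intermediates carry briarane numbers (C1 quaternary with Me-15; ten-membered ring C1–C10; six-membered ring C1, C10–C14 with C20 on C11; lactone O–C19(=O)–C17(Me-18)–C8 closed on C7; C16 on C5); the SMILES strings are definitive for stereochemistry.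

**Fragment A**

Step 1
Reactants: 1 methacrolein; 2 (E)-buta-1,3-dien-1-yl acetate
Product: 3 (1S,6R)-6-formyl-6-methylcyclohex-2-en-1-yl acetate
Conditions: (R)-o-tolyl oxazaborolidine·HNTf2 (10 mol %), CH2Cl2, −78 °C
Reagents that add atoms: none
Why: Catalytic asymmetric Diels–Alder reaction through the endo, "ortho" transition state, so the acetoxy-bearing diene carbon bonds to the methyl-bearing carbon and OAc ends cis to CHO (C14 and C1 set together), the boron-bound enal being shielded on one face by the catalyst (the antipodal catalyst is used if the sense proves opposite).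

Step 2
Reactants: 3 (1S,6R)-6-formyl-6-methylcyclohex-2-en-1-yl acetate; 4 vinylmagnesium bromide
Product: 6 (1S,6S)-6-[(1S)-1-hydroxyprop-2-en-1-yl]-6-methylcyclohex-2-en-1-yl acetate, via divinylzinc 5 (not isolated)
Conditions: 4 (2.4 equiv), ZnCl2 (1.2 equiv), THF then toluene/dioxane (Mg salts filtered off); (−)-MIB (10 mol %), 0 °C; aq. NH4Cl
Reagents that add atoms: none
Why: Amino-alcohol-catalysed asymmetric vinylzinc addition to the non-enolisable neopentyl aldehyde, the chiral zinc alkoxide catalyst delivering vinyl to the Si face to set C2 (S) while the acetate is untouched by the zinc reagent.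

Step 3
Reactants: 6 (1S,6S)-6-[(1S)-1-hydroxyprop-2-en-1-yl]-6-methylcyclohex-2-en-1-yl acetate
Product: 8 (1S,6S)-6-[(1S)-1,3-dihydroxypropyl]-6-methylcyclohex-2-en-1-yl acetate, via bis-boron adduct 7 (not isolated)
Conditions: 9-BBN (2.3 equiv), THF, 0 °C → rt; then H2O2, aq. NaHCO3, 0 °C
Reagents that add atoms: hydrogen peroxide OO
Why: Hydroboration–oxidation in which 9-BBN adds to the monosubstituted vinyl group far faster than to the ring cis-alkene and places boron on the terminal carbon, giving the primary C4 alcohol without a new stereocenter.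

Step 4
Reactants: 8 (1S,6S)-6-[(1S)-1,3-dihydroxypropyl]-6-methylcyclohex-2-en-1-yl acetate
Product: 9 (1S,6S)-6-[(1S)-1-hydroxy-3-(triethylsilyloxy)propyl]-6-methylcyclohex-2-en-1-yl acetate
Conditions: Et3SiCl (1.05 equiv), imidazole, CH2Cl2, −78 °C
Reagents that add atoms: chlorotriethylsilane CC[Si](Cl)(CC)CC
Why: Selective silylation of the primary alcohol over the hindered neopentyl secondary alcohol at low temperature.

Step 5
Reactants: 9 (1S,6S)-6-[(1S)-1-hydroxy-3-(triethylsilyloxy)propyl]-6-methylcyclohex-2-en-1-yl acetate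
Product: 10 (1S,6S)-6-[(1S)-1-acetoxy-3-(triethylsilyloxy)propyl]-6-methylcyclohex-2-en-1-yl acetate
Conditions: Ac2O, Et3N, DMAP (cat.), CH2Cl2, rt
Reagents that add atoms: acetic anhydride CC(=O)OC(C)=O
Why: DMAP-catalysed acetylation of the C2 alcohol; any earlier 1,3-acetyl shift between the C14 and C2 oxygens is harmless because both end as acetates.

Step 6
Reactants: 10 (1S,6S)-6-[(1S)-1-acetoxy-3-(triethylsilyloxy)propyl]-6-methylcyclohex-2-en-1-yl acetate
Product: 11 (1S,6S)-6-[(1S)-1-acetoxy-3-(triethylsilyloxy)propyl]-6-methyl-4-oxocyclohex-2-en-1-yl acetate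
Conditions: Rh2(cap)4 (dirhodium tetrakis(caprolactamate), 1 mol %), t-BuOOH (5 equiv), K2CO3, CH2Cl2, rt
Reagents that add atoms: tert-butyl hydroperoxide CC(C)(C)OO
Why: Catalytic allylic C–H oxidation in which the tert-butylperoxyl radical abstracts the unhindered C11–H (the C14–H is deactivated by its acetoxy group) and the allylic peroxide collapses to the C11 enone.

Step 7
Reactants: 11 (1S,6S)-6-[(1S)-1-acetoxy-3-(triethylsilyloxy)propyl]-6-methyl-4-oxocyclohex-2-en-1-yl acetate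
Product: 12 (1S,6S)-6-[(1S)-1-acetoxy-3-(triethylsilyloxy)propyl]-6-methyl-4-(trifluoromethanesulfonyloxy)cyclohexa-2,4-dien-1-yl acetate
Conditions: KN(SiMe3)2, THF, −78 °C; then Comins' reagent, −78 °C
Reagents that add atoms: N-(5-chloropyridin-2-yl)bis(trifluoromethanesulfonimide) O=S(=O)(N(c1ccc(Cl)cn1)S(=O)(=O)C(F)(F)F)C(F)(F)F
Why: Kinetic α′-deprotonation of the enone at C10 gives the cross-conjugated dienolate, which is trapped on oxygen as the enol triflate, ketone deprotonation at −78 °C outpacing that of the acetates.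

Step 8
Reactants: 12 (1S,6S)-6-[(1S)-1-acetoxy-3-(triethylsilyloxy)propyl]-6-methyl-4-(trifluoromethanesulfonyloxy)cyclohexa-2,4-dien-1-yl acetate; 13 (trimethylsilyl)methylmagnesium chloride
Product: 15 (1S,6S)-6-[(1S)-1-acetoxy-3-(triethylsilyloxy)propyl]-6-methyl-4-[(trimethylsilyl)methyl]cyclohexa-2,4-dien-1-yl acetate, via (trimethylsilyl)methylzinc chloride 14 (not isolated)
Conditions: 13, ZnCl2, THF, 0 °C; then 12, Pd(PPh3)4 (5 mol %), THF, rt
Reagents that add atoms: none
Why: Negishi cross-coupling of the alkenyl triflate with a β-hydrogen-free alkylzinc reagent, which tolerates the acetates and installs C20 as the allylsilane carbon.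

Step 9
Reactants: 15 (1S,6S)-6-[(1S)-1-acetoxy-3-(triethylsilyloxy)propyl]-6-methyl-4-[(trimethylsilyl)methyl]cyclohexa-2,4-dien-1-yl acetate
Product: 16 (1S,2R)-2-[(1S)-1-acetoxy-3-(triethylsilyloxy)propyl]-2-methyl-4-[(trimethylsilyl)methyl]cyclohex-3-en-1-yl acetate
Conditions: 2-nitrobenzenesulfonohydrazide, Et3N, CH2Cl2, rt
Reagents that add atoms: none
Why: Diimide reduction is selective for the cis-disubstituted C12=C13 bond over the trisubstituted C10=C11 allylsilane alkene flanked by the quaternary carbon.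

**Fragment B**

Step 10
Reactants: 17 ethynyltrimethylsilane; 18 (E)-3-iodoprop-2-en-1-ol
Product: 19 (E)-5-(trimethylsilyl)pent-2-en-4-yn-1-ol
Conditions: PdCl2(PPh3)2 (2 mol %), CuI (4 mol %), Et3N, THF, rt
Reagents that add atoms: none
Why: Sonogashira coupling of a vinyl iodide with retention of the E geometry.

Step 11
Reactants: 19 (E)-5-(trimethylsilyl)pent-2-en-4-yn-1-ol
Product: 20 [(2R,3R)-3-[(trimethylsilyl)ethynyl]oxiran-2-yl]methanol
Conditions: Ti(OiPr)4 (10 mol %), D-(−)-diethyl tartrate (12 mol %), t-BuOOH, 4 Å MS, CH2Cl2, −20 °C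
Reagents that add atoms: tert-butyl hydroperoxide CC(C)(C)OO
Why: Sharpless asymmetric epoxidation of the E-allylic alcohol, the D-tartrate–titanium complex delivering oxygen to the face that gives the (2R,3R)-epoxide while the alkyne is inert.

Step 12
Reactants: 20 [(2R,3R)-3-[(trimethylsilyl)ethynyl]oxiran-2-yl]methanol; 21 acrylic acid
Product: 22 (2R,3S)-1,2-dihydroxy-5-(trimethylsilyl)pent-4-yn-3-yl prop-2-enoate
Conditions: Ti(OiPr)4 (1.5 equiv), 21 (1.5 equiv), CH2Cl2, 0 °C → rt; aq. tartaric acid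
Reagents that add atoms: none
Why: Titanium-chelated 2,3-epoxy alcohol opening by the carboxylate at C3 (propargylic, remote from the Ti-bound primary oxygen) with inversion, which sets C7 (S) and installs the acrylate in one operation.

Step 13
Reactants: 22 (2R,3S)-1,2-dihydroxy-5-(trimethylsilyl)pent-4-yn-3-yl prop-2-enoate
Product: 23 (2R,3S)-2-hydroxy-1-(triethylsilyloxy)-5-(trimethylsilyl)pent-4-yn-3-yl prop-2-enoate
Conditions: Et3SiCl (1.05 equiv), imidazole, CH2Cl2, −78 °C
Reagents that add atoms: chlorotriethylsilane CC[Si](Cl)(CC)CC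
Why: Selective silylation of the primary (C9) hydroxyl, done cold and used at once to limit acrylate migration.

Step 14
Reactants: 23 (2R,3S)-2-hydroxy-1-(triethylsilyloxy)-5-(trimethylsilyl)pent-4-yn-3-yl prop-2-enoate
Product: 24 (3S)-2-oxo-1-(triethylsilyloxy)-5-(trimethylsilyl)pent-4-yn-3-yl prop-2-enoate
Conditions: Dess–Martin periodinane, CH2Cl2, 0 °C
Reagents that add atoms: none
Why: Non-basic Dess–Martin oxidation gives the C8 ketone without epimerising the acidic propargylic C7–H.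

Step 15
Reactants: 24 (3S)-2-oxo-1-(triethylsilyloxy)-5-(trimethylsilyl)pent-4-yn-3-yl prop-2-enoate
Product: 26 (3R,4R,5S)-4-hydroxy-3-methyl-4-[(triethylsilyloxy)methyl]-5-[(trimethylsilyl)ethynyl]oxolan-2-one, via disiloxanyl ether 25 (not isolated)
Conditions: Cu(OAc)2·H2O (5 mol %), rac-BINAP (5 mol %), (HMe2Si)2O, THF, 0 °C → rt; then aq. NH4F
Reagents that add atoms: none
Why: Copper hydride reductive aldol cyclisation in which conjugate hydride addition to the acrylate gives a (Z)-copper enolate that adds to the tethered ketone through a chelated chair-like transition state, so Me-18 and the new hydroxyl end cis (C17) and the C9 arm takes the position trans to the C7 alkynyl group to avoid eclipsing in the forming ring (C8).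

Step 16
Reactants: 26 (3R,4R,5S)-4-hydroxy-3-methyl-4-[(triethylsilyloxy)methyl]-5-[(trimethylsilyl)ethynyl]oxolan-2-one
Product: 27 (3R,4R,5S)-3-methyl-4-(triethylsilyloxy)-4-[(triethylsilyloxy)methyl]-5-[(trimethylsilyl)ethynyl]oxolan-2-one
Conditions: Et3SiOTf, 2,6-lutidine, CH2Cl2, −78 → 0 °C
Reagents that add atoms: triethylsilyl trifluoromethanesulfonate CC[Si](CC)(CC)OS(=O)(=O)C(F)(F)F
Why: Silyl triflate protection of the hindered tertiary alcohol under non-nucleophilic base, which blocks retro-aldol and translactonisation later.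

Step 17
Reactants: 27 (3R,4R,5S)-3-methyl-4-(triethylsilyloxy)-4-[(triethylsilyloxy)methyl]-5-[(trimethylsilyl)ethynyl]oxolan-2-one
Product: 28 (3R,4R,5S)-5-(iodoethynyl)-3-methyl-4-(triethylsilyloxy)-4-[(triethylsilyloxy)methyl]oxolan-2-one
Conditions: NIS, AgNO3 (10 mol %), DMF, rt, dark
Reagents that add atoms: N-iodosuccinimide O=C1CCC(=O)N1I
Why: Silver-catalysed iododesilylation converts the alkynylsilane directly into the 1-iodoalkyne through a silver acetylide.

Step 18
Reactants: 28 (3R,4R,5S)-5-(iodoethynyl)-3-methyl-4-(triethylsilyloxy)-4-[(triethylsilyloxy)methyl]oxolan-2-one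
Product: 29 (2S,3S,4R)-2-(iodoethynyl)-4-methyl-5-oxo-3-(triethylsilyloxy)oxolane-3-carbaldehyde
Conditions: (COCl)2, DMSO, CH2Cl2, −78 → −30 °C; iPr2NEt
Reagents that add atoms: none
Why: Swern conditions cleave and oxidise the primary triethylsilyl ether directly to the aldehyde while the tertiary silyl ether survives, and the product aldehyde has no α-hydrogen to epimerise.

**Union and endgame**

Step 19
Reactants: 16 (1S,2R)-2-[(1S)-1-acetoxy-3-(triethylsilyloxy)propyl]-2-methyl-4-[(trimethylsilyl)methyl]cyclohex-3-en-1-yl acetate; 29 (2S,3S,4R)-2-(iodoethynyl)-4-methyl-5-oxo-3-(triethylsilyloxy)oxolane-3-carbaldehyde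
Product: 30 (1S,2R,3S)-2-[(1S)-1-acetoxy-3-(triethylsilyloxy)propyl]-3-{(S)-hydroxy[(2S,3R,4R)-2-(iodoethynyl)-4-methyl-5-oxo-3-(triethylsilyloxy)oxolan-3-yl]methyl}-2-methyl-4-methylidenecyclohexyl acetate
Conditions: BF3·OEt2 (1.5 equiv), CH2Cl2, −78 → −40 °C
Reagents that add atoms: none
Why: Hosomi–Sakurai allylation (SE2′) in which C10 attacks the BF3-activated aldehyde from the ring face anti to the bulky C1 side chain (cis to Me-15, setting C10), the open antiperiplanar transition state of a γ-substituted allylsilane gives the 9,10-syn adduct (setting C9 against an aldehyde of weak intrinsic facial bias), and loss of silicon leaves the 11(20)-methylidene.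

Step 20
Reactants: 30 the C9 alcohol from step 19
Product: 31 (1S,2R,3S)-3-{(S)-acetoxy[(2S,3R,4R)-2-(iodoethynyl)-4-methyl-5-oxo-3-(triethylsilyloxy)oxolan-3-yl]methyl}-2-[(1S)-1-acetoxy-3-(triethylsilyloxy)propyl]-2-methyl-4-methylidenecyclohexyl acetate
Conditions: Ac2O, DMAP, pyridine, CH2Cl2, rt
Reagents that add atoms: acetic anhydride CC(=O)OC(C)=O
Why: DMAP-promoted acetylation of the hindered C9 secondary alcohol, which also removes the risk of translactonisation onto C19.

Step 21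
Reactants: 31 the C9 acetate from step 20
Product: 32 (1S,2R,3S)-3-{(S)-acetoxy[(2S,3R,4R)-2-(iodoethynyl)-4-methyl-5-oxo-3-(triethylsilyloxy)oxolan-3-yl]methyl}-2-[(1S)-1-acetoxy-3-oxopropyl]-2-methyl-4-methylidenecyclohexyl acetate
Conditions: (COCl)2, DMSO, CH2Cl2, −78 → −40 °C; iPr2NEt; cold pH 7 buffer
Reagents that add atoms: none
Why: Swern oxidative desilylation of the primary C4 triethylsilyl ether in the presence of the tertiary one, with hindered base and a cold buffered quench to avoid β-elimination of the C2 acetate.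

Step 22
Reactants: 32 the seco iodoalkyne aldehyde from step 21
Product: 34 ten-membered cycloalkynol (1R,2S,4R,7S,8R,9S,10S,14S,17R)-2,9,14-triacetoxy-4-hydroxy-8-(triethylsilyloxy)-5,6-didehydro-16-nor-briar-11(20)-en-19,7-olide, via trimethylsilyl ether 33 (not isolated)
Conditions: CrCl(TBOx) (10 mol %; TBOx = enantiopure tethered bis(8-quinolinolato) ligand, of the sense that gives 34), Mn powder (3 equiv), Me3SiCl (2 equiv), THF, 2 mM, slow addition of 32, rt; then aq. citric acid/MeOH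
Reagents that add atoms: none
Why: Proposed new method: a ligand-controlled, chromium-catalysed Nozaki–Hiyama–Kishi alkynylation run as a macrocyclisation, in which zerovalent manganese reduces the trivalent chromium chloride complex to divalent chromium, two divalent chromium centres cleave the C(sp)–I bond to give an alkynyl trivalent chromium species held in the chiral bis(quinolinolato) pocket, this adds to the chromium-bound C4 aldehyde on the face fixed by the ligand (4R, with the antipodal ligand as the control) and Me3SiCl silylates the chromium alkoxide to turn the metal over; the closest known reactions are the intermolecular enantioselective chromium-catalysed alkynylation of aldehydes with iodoalkynes and the stoichiometric CrCl2/NiCl2 closure of ten-membered enediyne carbinols, and the linear C4–C5≡C6–C7 unit should span the ring with little strain while high dilution suppresses dimerisation.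

Step 23
Reactants: 34 the ten-membered cycloalkynol from step 22
Product: 35 alkenylstannane (1R,2S,4R,5Z,7S,8R,9S,10S,14S,17R)-2,9,14-triacetoxy-4-hydroxy-5-(tributylstannyl)-8-(triethylsilyloxy)-16-nor-briara-5,11(20)-dien-19,7-olide
Conditions: [Cp*RuCl]4 (2.5 mol %), Bu3SnH (1.1 equiv), CH2Cl2, rt
Reagents that add atoms: tributylstannane CCCC[SnH](CCCC)CCCC
Why: Ruthenium-catalysed hydroxyl-directed trans-hydrostannation, the C4–OH hydrogen-bonding to the Ru–Cl unit so that tin goes to the proximal C5 and hydrogen adds trans at C6, which fixes the ring-trans C5=C6 geometry of the target.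

Step 24
Reactants: 35 the alkenylstannane from step 23
Product: 36 hydroxy enoate methyl (1R,2S,4R,5Z,7S,8S,9S,10S,14S,17R)-2,9,14-triacetoxy-4-hydroxy-8-(triethylsilyloxy)briara-5,11(20)-dien-19,7-olid-16-oate
Conditions: Pd(OAc)2 (10 mol %), Ph3As (20 mol %), 1,4-benzoquinone (1.5 equiv), CO (1 atm), MeOH, rt
Reagents that add atoms: carbon monoxide [C-]#[O+]; methanol CO
Why: Oxidative methoxycarbonylation of the alkenylstannane (transmetalation to divalent palladium, CO insertion, methanolysis, benzoquinone reoxidation) forms the C5–C16 bond with retention of alkene geometry.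

Step 25
Reactants: 36 the hydroxy enoate from step 24
Product: 37 methyl (1R,2S,4R,5Z,7S,8S,9S,10S,14S,17R)-2,4,9,14-tetraacetoxy-8-(triethylsilyloxy)briara-5,11(20)-dien-19,7-olid-16-oate
Conditions: Ac2O, pyridine, DMAP (cat.), CH2Cl2, 0 °C
Reagents that add atoms: acetic anhydride CC(=O)OC(C)=O
Why: Mild acetylation of the secondary allylic C4 alcohol, the tertiary C8 oxygen being silylated and inert.

Step 26
Reactants: 37 the tetraacetate silyl ether from step 25
Product: 38 CNP0209369.3, methyl (1R,2S,4R,5Z,7S,8S,9S,10S,14S,17R)-2,4,9,14-tetraacetoxy-8-hydroxybriara-5,11(20)-dien-19,7-olid-16-oate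
Conditions: HF·pyridine, THF, 0 °C → rt
Reagents that add atoms: none
Why: Fluoride-mediated cleavage of the tertiary triethylsilyl ether under buffered acidic conditions that leave the four acetates, the methyl ester and the lactone intact.

**Compound list**
1 | methacrolein | C=C(C)C=O | starting material
2 | (E)-buta-1,3-dien-1-yl acetate | CC(=O)O/C=C/C=C | starting material
3 | (1S,6R)-6-formyl-6-methylcyclohex-2-en-1-yl acetate | C1C=C[C@H](OC(C)=O)[C@](C)(C=O)C1 | intermediate
4 | vinylmagnesium bromide | C=C[Mg]Br | starting material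
5 | divinylzinc (formed in the flask) | C=C[Zn]C=C | intermediate
6 | (1S,6S)-6-[(1S)-1-hydroxyprop-2-en-1-yl]-6-methylcyclohex-2-en-1-yl acetate | C1C=C[C@H](OC(C)=O)[C@](C)([C@@H](O)C=C)C1 | intermediate
7 | bis-boron adduct of 6 (O-borinate at C2 and B-alkyl at C4, both 9-borabicyclo[3.3.1]nonan-9-yl; formed in the flask) | C1C=C[C@H](OC(C)=O)[C@](C)([C@@H](OB2C3CCCC2CCC3)CCB2C3CCCC2CCC3)C1 | intermediate
8 | (1S,6S)-6-[(1S)-1,3-dihydroxypropyl]-6-methylcyclohex-2-en-1-yl acetate | C1C=C[C@H](OC(C)=O)[C@](C)([C@@H](O)CCO)C1 | intermediate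
9 | (1S,6S)-6-[(1S)-1-hydroxy-3-(triethylsilyloxy)propyl]-6-methylcyclohex-2-en-1-yl acetate | C1C=C[C@H](OC(C)=O)[C@](C)([C@@H](O)CCO[Si](CC)(CC)CC)C1 | intermediate
10 | (1S,6S)-6-[(1S)-1-acetoxy-3-(triethylsilyloxy)propyl]-6-methylcyclohex-2-en-1-yl acetate | C1C=C[C@H](OC(C)=O)[C@](C)([C@@H](OC(C)=O)CCO[Si](CC)(CC)CC)C1 | intermediate
11 | (1S,6S)-6-[(1S)-1-acetoxy-3-(triethylsilyloxy)propyl]-6-methyl-4-oxocyclohex-2-en-1-yl acetate | O=C1C=C[C@H](OC(C)=O)[C@](C)([C@@H](OC(C)=O)CCO[Si](CC)(CC)CC)C1 | intermediate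
12 | (1S,6S)-6-[(1S)-1-acetoxy-3-(triethylsilyloxy)propyl]-6-methyl-4-(trifluoromethanesulfonyloxy)cyclohexa-2,4-dien-1-yl acetate | FC(F)(F)S(=O)(=O)OC1C=C[C@H](OC(C)=O)[C@](C)([C@@H](OC(C)=O)CCO[Si](CC)(CC)CC)C=1 | intermediate
13 | (trimethylsilyl)methylmagnesium chloride | C[Si](C)(C)C[Mg]Cl | starting material
14 | (trimethylsilyl)methylzinc chloride (formed in the flask) | C[Si](C)(C)C[Zn]Cl | intermediate
15 | (1S,6S)-6-[(1S)-1-acetoxy-3-(triethylsilyloxy)propyl]-6-methyl-4-[(trimethylsilyl)methyl]cyclohexa-2,4-dien-1-yl acetate | C[Si](C)(C)CC1C=C[C@H](OC(C)=O)[C@](C)([C@@H](OC(C)=O)CCO[Si](CC)(CC)CC)C=1 | intermediate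
16 | fragment A, (1S,2R)-2-[(1S)-1-acetoxy-3-(triethylsilyloxy)propyl]-2-methyl-4-[(trimethylsilyl)methyl]cyclohex-3-en-1-yl acetate | C[Si](C)(C)CC1CC[C@H](OC(C)=O)[C@](C)([C@@H](OC(C)=O)CCO[Si](CC)(CC)CC)C=1 | intermediate
17 | ethynyltrimethylsilane | C[Si](C)(C)C#C | starting material
18 | (E)-3-iodoprop-2-en-1-ol | OC/C=C/I | starting material
19 | (E)-5-(trimethylsilyl)pent-2-en-4-yn-1-ol | C[Si](C)(C)C#C/C=C/CO | intermediate
20 | [(2R,3R)-3-[(trimethylsilyl)ethynyl]oxiran-2-yl]methanol | C[Si](C)(C)C#C[C@H]1O[C@@H]1CO | intermediate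
21 | acrylic acid | C=CC(=O)O | starting material
22 | (2R,3S)-1,2-dihydroxy-5-(trimethylsilyl)pent-4-yn-3-yl prop-2-enoate | C[Si](C)(C)C#C[C@H](OC(=O)C=C)[C@H](O)CO | intermediate
23 | (2R,3S)-2-hydroxy-1-(triethylsilyloxy)-5-(trimethylsilyl)pent-4-yn-3-yl prop-2-enoate | C[Si](C)(C)C#C[C@H](OC(=O)C=C)[C@H](O)CO[Si](CC)(CC)CC | intermediate
24 | (3S)-2-oxo-1-(triethylsilyloxy)-5-(trimethylsilyl)pent-4-yn-3-yl prop-2-enoate | C[Si](C)(C)C#C[C@H](OC(=O)C=C)C(=O)CO[Si](CC)(CC)CC | intermediate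
25 | O-(1,1,3,3-tetramethyldisiloxanyl) ether of 26 at the tertiary oxygen (formed in the flask) | C[Si](C)(C)C#C[C@@H]1OC(=O)[C@H](C)[C@@]1(O[Si](C)(C)O[SiH](C)C)CO[Si](CC)(CC)CC | intermediate
26 | (3R,4R,5S)-4-hydroxy-3-methyl-4-[(triethylsilyloxy)methyl]-5-[(trimethylsilyl)ethynyl]oxolan-2-one (Me, OH and alkynyl all cis) | C[Si](C)(C)C#C[C@@H]1OC(=O)[C@H](C)[C@@]1(O)CO[Si](CC)(CC)CC | intermediate
27 | (3R,4R,5S)-3-methyl-4-(triethylsilyloxy)-4-[(triethylsilyloxy)methyl]-5-[(trimethylsilyl)ethynyl]oxolan-2-one | C[Si](C)(C)C#C[C@@H]1OC(=O)[C@H](C)[C@@]1(O[Si](CC)(CC)CC)CO[Si](CC)(CC)CC | intermediate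
28 | (3R,4R,5S)-5-(iodoethynyl)-3-methyl-4-(triethylsilyloxy)-4-[(triethylsilyloxy)methyl]oxolan-2-one | IC#C[C@@H]1OC(=O)[C@H](C)[C@@]1(O[Si](CC)(CC)CC)CO[Si](CC)(CC)CC | intermediate
29 | fragment B, (2S,3S,4R)-2-(iodoethynyl)-4-methyl-5-oxo-3-(triethylsilyloxy)oxolane-3-carbaldehyde | IC#C[C@@H]1OC(=O)[C@H](C)[C@@]1(O[Si](CC)(CC)CC)C=O | intermediate
30 | (1S,2R,3S)-2-[(1S)-1-acetoxy-3-(triethylsilyloxy)propyl]-3-{(S)-hydroxy[(2S,3R,4R)-2-(iodoethynyl)-4-methyl-5-oxo-3-(triethylsilyloxy)oxolan-3-yl]methyl}-2-methyl-4-methylidenecyclohexyl acetate | C=C1CC[C@H](OC(C)=O)[C@](C)([C@@H](OC(C)=O)CCO[Si](CC)(CC)CC)[C@H]1[C@H](O)[C@]2(O[Si](CC)(CC)CC)[C@@H](C)C(=O)O[C@H]2C#CI | intermediate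
31 | (1S,2R,3S)-3-{(S)-acetoxy[(2S,3R,4R)-2-(iodoethynyl)-4-methyl-5-oxo-3-(triethylsilyloxy)oxolan-3-yl]methyl}-2-[(1S)-1-acetoxy-3-(triethylsilyloxy)propyl]-2-methyl-4-methylidenecyclohexyl acetate | C=C1CC[C@H](OC(C)=O)[C@](C)([C@@H](OC(C)=O)CCO[Si](CC)(CC)CC)[C@H]1[C@H](OC(C)=O)[C@]2(O[Si](CC)(CC)CC)[C@@H](C)C(=O)O[C@H]2C#CI | intermediate
32 | (1S,2R,3S)-3-{(S)-acetoxy[(2S,3R,4R)-2-(iodoethynyl)-4-methyl-5-oxo-3-(triethylsilyloxy)oxolan-3-yl]methyl}-2-[(1S)-1-acetoxy-3-oxopropyl]-2-methyl-4-methylidenecyclohexyl acetate | C=C1CC[C@H](OC(C)=O)[C@](C)([C@@H](OC(C)=O)CC=O)[C@H]1[C@H](OC(C)=O)[C@]2(O[Si](CC)(CC)CC)[C@@H](C)C(=O)O[C@H]2C#CI | intermediate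
33 | 4-O-trimethylsilyl ether of 34 (formed in the flask) | C=C1CC[C@H](OC(C)=O)[C@]2(C)[C@@H](OC(C)=O)C[C@@H](O[Si](C)(C)C)C#C[C@@H]3OC(=O)[C@H](C)[C@@]3(O[Si](CC)(CC)CC)[C@@H](OC(C)=O)[C@@H]12 | intermediate
34 | ten-membered cycloalkynol (1R,2S,4R,7S,8R,9S,10S,14S,17R)-2,9,14-triacetoxy-4-hydroxy-8-(triethylsilyloxy)-5,6-didehydro-16-nor-briar-11(20)-en-19,7-olide | C=C1CC[C@H](OC(C)=O)[C@]2(C)[C@@H](OC(C)=O)C[C@@H](O)C#C[C@@H]3OC(=O)[C@H](C)[C@@]3(O[Si](CC)(CC)CC)[C@@H](OC(C)=O)[C@@H]12 | intermediate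
35 | alkenylstannane (1R,2S,4R,5Z,7S,8R,9S,10S,14S,17R)-2,9,14-triacetoxy-4-hydroxy-5-(tributylstannyl)-8-(triethylsilyloxy)-16-nor-briara-5,11(20)-dien-19,7-olide (C4 and C7 trans across C5=C6) | C=C1CC[C@H](OC(C)=O)[C@]2(C)[C@@H](OC(C)=O)C[C@@H](O)/C([Sn](CCCC)(CCCC)CCCC)=C/[C@@H]3OC(=O)[C@H](C)[C@@]3(O[Si](CC)(CC)CC)[C@@H](OC(C)=O)[C@@H]12 | intermediate
36 | methyl (1R,2S,4R,5Z,7S,8S,9S,10S,14S,17R)-2,9,14-triacetoxy-4-hydroxy-8-(triethylsilyloxy)briara-5,11(20)-dien-19,7-olid-16-oate | C=C1CC[C@H](OC(C)=O)[C@]2(C)[C@@H](OC(C)=O)C[C@@H](O)/C(C(=O)OC)=C/[C@@H]3OC(=O)[C@H](C)[C@@]3(O[Si](CC)(CC)CC)[C@@H](OC(C)=O)[C@@H]12 | intermediate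
37 | methyl (1R,2S,4R,5Z,7S,8S,9S,10S,14S,17R)-2,4,9,14-tetraacetoxy-8-(triethylsilyloxy)briara-5,11(20)-dien-19,7-olid-16-oate | C=C1CC[C@H](OC(C)=O)[C@]2(C)[C@@H](OC(C)=O)C[C@@H](OC(C)=O)/C(C(=O)OC)=C/[C@@H]3OC(=O)[C@H](C)[C@@]3(O[Si](CC)(CC)CC)[C@@H](OC(C)=O)[C@@H]12 | intermediate
38 | CNP0209369.3, methyl (1R,2S,4R,5Z,7S,8S,9S,10S,14S,17R)-2,4,9,14-tetraacetoxy-8-hydroxybriara-5,11(20)-dien-19,7-olid-16-oate | C=C1CC[C@H](OC(C)=O)[C@]2(C)[C@@H](OC(C)=O)C[C@@H](OC(C)=O)/C(C(=O)OC)=C/[C@@H]3OC(=O)[C@H](C)[C@@]3(O)[C@@H](OC(C)=O)[C@@H]12 | target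

**Step count**
Total steps: 26 (fragment A, steps 1–9; fragment B, steps 10–18; union and endgame, steps 19–26).
Longest linear sequence: 17 steps (either fragment, 9 steps, plus steps 19–26).

**Three steps most likely to fail**

Step 19 (Hosomi–Sakurai union). Both partners are neopentyl-type, and the 9,10-syn outcome rests on an open transition state. The fallback sets out from enone 11. Soft enolisation (t-BuMe2SiOTf, Et3N) gives the cross-conjugated silyl dienol ether (1S,6S)-6-[(1S)-1-acetoxy-3-(triethylsilyloxy)propyl]-4-(tert-butyldimethylsilyloxy)-6-methylcyclohexa-2,4-dien-1-yl acetate F1. Diimide reduction of its disubstituted alkene gives the regiodefined silyl enol ether (1S,2R)-2-[(1S)-1-acetoxy-3-(triethylsilyloxy)propyl]-4-(tert-butyldimethylsilyloxy)-2-methylcyclohex-3-en-1-yl acetate F2. A BF3·OEt2-mediated Mukaiyama aldol with aldehyde 29 gives the 11-oxo analogue of 30 F3. Methylenation of the ketone with the Zn/CH2Br2/TiCl4 reagent returns to the route at 30.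

Step 22 (new chromium-catalysed ring closure). Catalyst turnover, ring strain and C4 facial control are all untested on this substrate. The fallback uses known chemistry and sets out from 32. A stoichiometric Nozaki–Hiyama–Kishi cyclisation (CrCl2 in excess, NiCl2 1 mol %, THF, high dilution), of the kind used to close ten-membered enediyne carbinols, gives 34 together with its C4 epimer, the (4S)-cycloalkynol F4. Dess–Martin oxidation of the mixture gives the macrocyclic 4-oxo ynone F5. Reduction with (R)-Me-CBS oxazaborolidine and catecholborane at −78 °C (alkynyl as the small group) returns to the route at 34.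

Step 23 (trans-hydrostannation inside the ten-membered ring). The trans addition must build a strained ring-trans alkene and must be steered by the C4 hydroxyl alone. The fallback sets out from 34. An O-directed free-radical hydrostannation (Ph3SnH, catalytic Et3B, air, toluene, rt) gives the (Z)-5-triphenylstannyl allylic alcohol F6 by a radical chain instead of a ruthenium cycle. Iododestannylation (I2, CH2Cl2, 0 °C) gives the 5-iodo alkene F7. Classical carbonylation (PdCl2(PPh3)2, CO, MeOH, Et3N) returns to the route at 36.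

**Further compounds**
F1 | step 19 | (1S,6S)-6-[(1S)-1-acetoxy-3-(triethylsilyloxy)propyl]-4-(tert-butyldimethylsilyloxy)-6-methylcyclohexa-2,4-dien-1-yl acetate | CC(C)(C)[Si](C)(C)OC1C=C[C@H](OC(C)=O)[C@](C)([C@@H](OC(C)=O)CCO[Si](CC)(CC)CC)C=1
F2 | step 19 | (1S,2R)-2-[(1S)-1-acetoxy-3-(triethylsilyloxy)propyl]-4-(tert-butyldimethylsilyloxy)-2-methylcyclohex-3-en-1-yl acetate | CC(C)(C)[Si](C)(C)OC1CC[C@H](OC(C)=O)[C@](C)([C@@H](OC(C)=O)CCO[Si](CC)(CC)CC)C=1
F3 | step 19 | 11-oxo analogue of 30 (C11 ketone in place of the methylidene) | O=C1CC[C@H](OC(C)=O)[C@](C)([C@@H](OC(C)=O)CCO[Si](CC)(CC)CC)[C@H]1[C@H](O)[C@]2(O[Si](CC)(CC)CC)[C@@H](C)C(=O)O[C@H]2C#CI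
F4 | step 22 | (4S)-cycloalkynol, C4 epimer of 34 | C=C1CC[C@H](OC(C)=O)[C@]2(C)[C@@H](OC(C)=O)C[C@H](O)C#C[C@@H]3OC(=O)[C@H](C)[C@@]3(O[Si](CC)(CC)CC)[C@@H](OC(C)=O)[C@@H]12
F5 | step 22 | macrocyclic 4-oxo ynone | C=C1CC[C@H](OC(C)=O)[C@]2(C)[C@@H](OC(C)=O)CC(=O)C#C[C@@H]3OC(=O)[C@H](C)[C@@]3(O[Si](CC)(CC)CC)[C@@H](OC(C)=O)[C@@H]12
F6 | step 23 | (Z)-5-triphenylstannyl allylic alcohol (analogue of 35) | C=C1CC[C@H](OC(C)=O)[C@]2(C)[C@@H](OC(C)=O)C[C@@H](O)/C([Sn](c4ccccc4)(c5ccccc5)c6ccccc6)=C/[C@@H]3OC(=O)[C@H](C)[C@@]3(O[Si](CC)(CC)CC)[C@@H](OC(C)=O)[C@@H]12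
F7 | step 23 | 5-iodo alkene (C4 and C7 trans) | C=C1CC[C@H](OC(C)=O)[C@]2(C)[C@@H](OC(C)=O)C[C@@H](O)/C(I)=C/[C@@H]3OC(=O)[C@H](C)[C@@]3(O[Si](CC)(CC)CC)[C@@H](OC(C)=O)[C@@H]12
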